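**Retrosynthetic overview**

1. Locants used: C1 furanone C=O, C2 furanone CH, C3 furanone O–C=, C4 C(=C15H2), C5 CHOH, C6 CH–O-methacryloyl, C7/C8 lactone ring-fusion CH and CH–O, C9 CH2, C10 C(C14H3)–O, C11/C12/C13 lactone Cα, C=O and =CH2.
2. Ten-membered carbocycle (last ring): C4–C5 by intramolecular Nozaki–Hiyama–Kishi addition of a C4 enol triflate to a C5 aldehyde that already carries the C6 methacrylate; this also sets C5.
3. Butyrolactone (key): O–C8 and C11–C7 are made together by an oxidative radical [3+2] annulation of a (Z)-C7=C8 alkene with a malonic half-ester hung on O5. The enabling feature is that the lactone Cα (C11) lies 1,5 to the oxygen on C5, so C11, the tether carbonyl, O5, C5, C6 and C7 close a temporary six-membered lactone; this ring is cut afterwards, its carbonyl leaving as CO2 while C13 is put on.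
4. Furanone (first ring built): O–C3 by 5-endo cyclization of a C10-hydroxy ynedione; C9–C10 from alkynyl opening of an (R)-2-methylglycidol ether; C6 from (R)-solketal; the (Z)-alkene from semihydrogenation.
5. Ring order: furanone, then tether lactone plus butyrolactone in one operation, tether lactone opened, ten-membered ring last.

Key step: step 12

Remark: the configuration at the malonate carbon C11 of 17 to 20 is of no consequence (C11 becomes sp2) and is left open in the SMILES; 11 is a mixture of carbinol epimers that converge in step 8; (R)-2-methylglycidol is taken as a catalogue compound.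

**Route**

Step 1
Reactants: 1 (R)-solketal
Product: 3 (R)-4-ethynyl-2,2-dimethyl-1,3-dioxolane, via aldehyde 2 (not isolated)
Conditions: TEMPO (cat.), PhI(OAc)2, CH2Cl2, rt; then K2CO3, MeOH, dimethyl (1-diazo-2-oxopropyl)phosphonate, 0 °C to rt
Reagents that add atoms: dimethyl (1-diazo-2-oxopropyl)phosphonate CC(=O)C(=[N+]=[N-])P(=O)(OC)OC
Why: Nitroxyl-catalysed alcohol oxidation followed by Ohira–Bestmann (Seyferth–Gilbert) homologation of the crude aldehyde under mild carbonate conditions should carry the dioxolane stereocentre (later C6) over unchanged.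

Step 2
Reactants: 4 (R)-2-methylglycidol
Product: 5 (S)-tert-butyldimethyl[(2-methyloxiran-2-yl)methoxy]silane
Conditions: TBSCl, imidazole, CH2Cl2, 0 °C to rt
Reagents that add atoms: tert-butyldimethylsilyl chloride CC(C)(C)[Si](C)(C)Cl
Why: Standard silylation of the primary alcohol; the quaternary epoxide carbon (later C10) is untouched and only its descriptor changes.

Step 3
Reactants: 3 (R)-4-ethynyl-2,2-dimethyl-1,3-dioxolane; 5 silyl ether of (R)-2-methylglycidol
Product: 6 (2S)-1-[(tert-butyldimethylsilyl)oxy]-5-[(4R)-2,2-dimethyl-1,3-dioxolan-4-yl]-2-methylpent-4-yn-2-ol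
Conditions: 3, n-BuLi, THF, −78 °C; BF3·OEt2; then 5, −78 °C
Reagents that add atoms: none
Why: BF3-promoted opening of a terminal epoxide by an alkynyllithium should occur at the unsubstituted CH2 (C9), so the C10–O bond and its configuration stay intact.

Step 4
Reactants: 6 alkynol
Product: 7 (2S,4Z)-1-[(tert-butyldimethylsilyl)oxy]-5-[(4R)-2,2-dimethyl-1,3-dioxolan-4-yl]-2-methylpent-4-en-2-ol
Conditions: H2 (1 atm), Pd on CaCO3 poisoned with Pb(OAc)2, quinoline, EtOAc, rt
Reagents that add atoms: none
Why: Lindlar-type syn semihydrogenation should give the (Z)-alkene that the key step needs for allylic 1,3-strain control.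

Step 5
Reactants: 7 (Z)-alkenol silyl ether
Product: 8 (2S,4Z)-5-[(4R)-2,2-dimethyl-1,3-dioxolan-4-yl]-2-methylpent-4-ene-1,2-diol
Conditions: Bu4NF, THF, 0 °C to rt
Reagents that add atoms: none
Why: Fluoride cleavage of the primary silyl ether; nothing else in the molecule is fluoride-labile.

Step 6
Reactants: 8 diol
Product: 9 (2S,4Z)-5-[(4R)-2,2-dimethyl-1,3-dioxolan-4-yl]-2-hydroxy-2-methylpent-4-enal
Conditions: IBX, DMSO, rt
Reagents that add atoms: none
Why: IBX oxidizes the primary alcohol of a 1,2-diol to the aldehyde without glycol cleavage; the tertiary hydroxyl is inert and the quaternary α-carbon cannot epimerize.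

Step 7
Reactants: 9 hydroxy aldehyde; 10 but-3-yn-2-ol
Product: 11 (6S,8Z)-9-[(4R)-2,2-dimethyl-1,3-dioxolan-4-yl]-6-methylnon-8-en-3-yne-2,5,6-triol
Conditions: 10, n-BuLi (2 equiv per 10), THF, −78 to −20 °C; then 9, −78 to 0 °C
Reagents that add atoms: none
Why: 1,2-Addition of the alkynyl dianion to the aldehyde (excess reagent absorbs the free hydroxyl); both carbinol centres are oxidized next, so their configuration is irrelevant.

Step 8
Reactants: 11 triol
Product: 13 (2S)-5-acetyl-2-{(2Z)-3-[(4R)-2,2-dimethyl-1,3-dioxolan-4-yl]prop-2-en-1-yl}-2-methylfuran-3(2H)-one, via ynedione 12 (not isolated)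
Conditions: DMP, CH2Cl2, 0 °C to rt; then Et3N (cat.), CH2Cl2, rt
Reagents that add atoms: none
Why: Dess–Martin oxidation of both propargylic alcohols gives the ynedione, whose tertiary hydroxyl should add 5-endo-dig to the alkyne carbon β to the C1 ketone (base-catalysed cyclization of an α'-hydroxy ynone to a 3(2H)-furanone), since attack at the other alkyne carbon would need a four-membered ring.

Step 9
Reactants: 13 acetylfuranone
Product: 14 1-[(5S)-5-{(2Z)-3-[(4R)-2,2-dimethyl-1,3-dioxolan-4-yl]prop-2-en-1-yl}-5-methyl-4-oxo-4,5-dihydrofuran-2-yl]ethenyl trifluoromethanesulfonate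
Conditions: KN(SiMe3)2, THF, −78 °C; PhNTf2, −78 to −20 °C
Reagents that add atoms: N-phenylbis(trifluoromethanesulfonimide) O=S(=O)(N(c1ccccc1)S(=O)(=O)C(F)(F)F)C(F)(F)F
Why: Kinetic enolization at the only enolizable position (the acetyl CH3) and O-sulfonylation should give the 2-triflyloxy diene, the alkenyl partner for the final ring closure.

Step 10
Reactants: 14 enol triflate acetonide
Product: 15 1-{(5S)-5-[(2Z,4R)-4,5-dihydroxypent-2-en-1-yl]-5-methyl-4-oxo-4,5-dihydrofuran-2-yl}ethenyl trifluoromethanesulfonate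
Conditions: AcOH/H2O (4:1), 40 °C
Reagents that add atoms: none
Why: Acid hydrolysis of the isopropylidene acetal; the enol triflate and the furanone tolerate aqueous acetic acid.

Step 11
Reactants: 15 diol
Product: 16 3-{[(2R,3Z)-2-hydroxy-5-[(2S)-2-methyl-3-oxo-5-(1-{[(trifluoromethyl)sulfonyl]oxy}ethenyl)-2,3-dihydrofuran-2-yl]pent-3-en-1-yl]oxy}-3-oxopropanoic acid
Conditions: Meldrum's acid (1.05 equiv), toluene, 80 °C
Reagents that add atoms: 2,2-dimethyl-1,3-dioxane-4,6-dione CC1(C)OC(=O)CC(=O)O1
Why: Alcoholysis of Meldrum's acid with loss of acetone should place the malonic half-ester on the primary hydroxyl (O5), which is both the faster and the thermodynamically preferred ester position.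

Step 12
Reactants: 16 malonic half-ester
Product: 17 (5R,6S,7S)-5-hydroxy-7-{[(2S)-2-methyl-3-oxo-5-(1-{[(trifluoromethyl)sulfonyl]oxy}ethenyl)-2,3-dihydrofuran-2-yl]methyl}-3,8-dioxabicyclo[4.3.0]nonane-2,9-dione
Conditions: Mn(OAc)3·2H2O (2.2 equiv), Cu(OAc)2·H2O (1 equiv), degassed AcOH, 0.005 M, 50 °C
Reagents that add atoms: none
Why: Mn(OAc)3 oxidizes the enolized malonic half-ester to a manganese-bound electrophilic C11 radical that adds 6-exo-trig to C7 of the (Z)-alkene, closing the temporary six-membered lactone (C11, tether C=O, O5, C5, C6, C7); the secondary C8 radical is captured by carboxylate-bound Cu(OAc)2 and the alkylcopper intermediate collapses by C–O bond formation with the free carboxyl (5-exo closure of the butyrolactone), releasing monovalent copper that Mn(OAc)3 reoxidizes. The closest known reaction types are the Mn(OAc)3/Cu(OAc)2 oxidative cyclization–lactonization of alkenyl malonates (allylic malonates give fused bis-lactones) and the trivalent-manganese [3+2] lactone annulation of alkenes with malonic half-esters. C7 is controlled by the C6 stereocentre through a chair-like transition state in which allylic 1,3-strain of the (Z)-alkene holds H6 in the alkene plane, so that C5 brings C11 to the face opposite the C6 hydroxyl (C6–O and C8 both equatorial and trans on the new six-membered ring), which is the 6,7-relationship of 23. C8 is set in the C–O closure, where C9 takes the convex position trans to C6 on the butyrolactone, the usual trans-β,γ outcome of this lactonization and the trans 7,8-fusion of 23. The step needs exo attack at C7 rather than C8 and capture of the C8 radical by copper faster than its addition to the furanone or the dienyl triflate; the five-atom tether and the 1,2-disubstituted alkene secure the first, and copper held on the substrate carboxylate, the full equivalent of Cu(OAc)2 and high dilution secure the second. The configuration at C11 is lost later and does not matter.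

Step 13
Reactants: 17 hydroxy bis-lactone
Product: 18 (5R,6R,7S)-7-{[(2S)-2-methyl-3-oxo-5-(1-{[(trifluoromethyl)sulfonyl]oxy}ethenyl)-2,3-dihydrofuran-2-yl]methyl}-2,9-dioxo-3,8-dioxabicyclo[4.3.0]nonan-5-yl 2-methylprop-2-enoate
Conditions: methacrylic anhydride, DMAP (cat.), pyridine, CH2Cl2, 0 °C to rt
Reagents that add atoms: methacrylic anhydride C=C(C)C(=O)OC(=O)C(C)=C
Why: DMAP-catalysed acylation of the only free hydroxyl (C6–OH) while O5 is still locked in the tether lactone, so the ester is placed without ambiguity.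

Step 14
Reactants: 18 methacrylate bis-lactone
Product: 19 1-[(dimethylamino)methyl] derivative of 18 (Mannich base at the malonate carbon C11)
Conditions: CH2=NMe2+ I− (1.5 equiv), Et3N (1.5 equiv), CH2Cl2, rt
Reagents that add atoms: N,N-dimethylmethyleneiminium iodide C=[N+](C)C.[I-]
Why: Mannich alkylation of the acidic malonate-type C11–H between the two lactone carbonyls should install C13 without touching the esters.

Step 15
Reactants: 19 Mannich base
Product: 21 (1R)-2-hydroxy-1-[(2S,3R)-2-{[(2S)-2-methyl-3-oxo-5-(1-{[(trifluoromethyl)sulfonyl]oxy}ethenyl)-2,3-dihydrofuran-2-yl]methyl}-4-methylidene-5-oxooxolan-3-yl]ethyl 2-methylprop-2-enoate, via ammonium iodide 20 (not isolated)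
Conditions: MeI, MeCN, rt; then NaHCO3, THF/H2O, 0 °C
Reagents that add atoms: none
Why: Quaternization gives a non-enolizable, doubly activated malonate in which bicarbonate should hydrolyse the six-membered lactone (primary alkoxide leaving group, far faster than the butyrolactone or the methacrylate), and the resulting β-ammonio carboxylate loses CO2 and NMe3 in a Grob-type decarboxylative elimination, the classical Mannich-base route to α-methylene lactones.

Step 16
Reactants: 21 primary alcohol
Product: 22 (1R)-2-oxo-1-[(2S,3R)-2-{[(2S)-2-methyl-3-oxo-5-(1-{[(trifluoromethyl)sulfonyl]oxy}ethenyl)-2,3-dihydrofuran-2-yl]methyl}-4-methylidene-5-oxooxolan-3-yl]ethyl 2-methylprop-2-enoate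
Conditions: DMP, CH2Cl2, 0 °C to rt
Reagents that add atoms: none
Why: Neutral Dess–Martin oxidation; the α-acyloxy aldehyde is used crude to avoid epimerization at C6 and acyl migration.

Step 17
Reactants: 22 aldehyde enol triflate
Product: 23 CNP0142847.1
Conditions: CrCl2 (10 equiv), NiCl2 (0.1 equiv), DMSO/THF, rt, slow addition to 0.002 M
Reagents that add atoms: none
Why: Nozaki–Hiyama–Kishi reaction: zerovalent nickel inserts into the enol triflate, transmetalation to trivalent chromium gives an alkenylchromium that adds to the aldehyde and closes the ten-membered carbocycle, and C5 should be set by polar Felkin–Anh addition (C6–O anti to the incoming C4), which gives the 5,6-anti relationship of 23; esters, the enone and the methylene lactone are tolerated.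

**Compound list**

1 | (R)-(2,2-dimethyl-1,3-dioxolan-4-yl)methanol, (R)-solketal | OC[C@@H]1COC(C)(C)O1 | starting material
2 | (S)-2,2-dimethyl-1,3-dioxolane-4-carbaldehyde | O=C[C@@H]1COC(C)(C)O1 | intermediate (not isolated)
3 | (R)-4-ethynyl-2,2-dimethyl-1,3-dioxolane | C#C[C@@H]1COC(C)(C)O1 | intermediate
4 | (R)-(2-methyloxiran-2-yl)methanol, (R)-2-methylglycidol | C[C@@]1(CO)CO1 | starting material
5 | (S)-tert-butyldimethyl[(2-methyloxiran-2-yl)methoxy]silane | C[C@@]1(CO[Si](C)(C)C(C)(C)C)CO1 | intermediate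
6 | (2S)-1-[(tert-butyldimethylsilyl)oxy]-5-[(4R)-2,2-dimethyl-1,3-dioxolan-4-yl]-2-methylpent-4-yn-2-ol | CC(C)(C)[Si](C)(C)OC[C@@](C)(O)CC#C[C@@H]1COC(C)(C)O1 | intermediate
7 | (2S,4Z)-1-[(tert-butyldimethylsilyl)oxy]-5-[(4R)-2,2-dimethyl-1,3-dioxolan-4-yl]-2-methylpent-4-en-2-ol | CC(C)(C)[Si](C)(C)OC[C@@](C)(O)C/C=C\[C@@H]1COC(C)(C)O1 | intermediate
8 | (2S,4Z)-5-[(4R)-2,2-dimethyl-1,3-dioxolan-4-yl]-2-methylpent-4-ene-1,2-diol | OC[C@@](C)(O)C/C=C\[C@@H]1COC(C)(C)O1 | intermediate
9 | (2S,4Z)-5-[(4R)-2,2-dimethyl-1,3-dioxolan-4-yl]-2-hydroxy-2-methylpent-4-enal | O=C[C@@](C)(O)C/C=C\[C@@H]1COC(C)(C)O1 | intermediate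
10 | but-3-yn-2-ol (racemic) | CC(O)C#C | starting material
11 | (6S,8Z)-9-[(4R)-2,2-dimethyl-1,3-dioxolan-4-yl]-6-methylnon-8-en-3-yne-2,5,6-triol (epimer mixture at C2 and C5) | CC(O)C#CC(O)[C@@](C)(O)C/C=C\[C@@H]1COC(C)(C)O1 | intermediate
12 | (6S,8Z)-9-[(4R)-2,2-dimethyl-1,3-dioxolan-4-yl]-6-hydroxy-6-methylnon-8-en-3-yne-2,5-dione | CC(=O)C#CC(=O)[C@@](C)(O)C/C=C\[C@@H]1COC(C)(C)O1 | intermediate (not isolated)
13 | (2S)-5-acetyl-2-{(2Z)-3-[(4R)-2,2-dimethyl-1,3-dioxolan-4-yl]prop-2-en-1-yl}-2-methylfuran-3(2H)-one | CC(=O)C1=CC(=O)[C@](C)(C/C=C\[C@@H]2COC(C)(C)O2)O1 | intermediate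
14 | 1-[(5S)-5-{(2Z)-3-[(4R)-2,2-dimethyl-1,3-dioxolan-4-yl]prop-2-en-1-yl}-5-methyl-4-oxo-4,5-dihydrofuran-2-yl]ethenyl trifluoromethanesulfonate | C=C(OS(=O)(=O)C(F)(F)F)C1=CC(=O)[C@](C)(C/C=C\[C@@H]2COC(C)(C)O2)O1 | intermediate
15 | 1-{(5S)-5-[(2Z,4R)-4,5-dihydroxypent-2-en-1-yl]-5-methyl-4-oxo-4,5-dihydrofuran-2-yl}ethenyl trifluoromethanesulfonate | C=C(OS(=O)(=O)C(F)(F)F)C1=CC(=O)[C@](C)(C/C=C\[C@@H](O)CO)O1 | intermediate
16 | malonic half-ester of the primary hydroxyl of 15 (name as in step 11) | C=C(OS(=O)(=O)C(F)(F)F)C1=CC(=O)[C@](C)(C/C=C\[C@@H](O)COC(=O)CC(=O)O)O1 | intermediate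
17 | (5R,6S,7S)-5-hydroxy-7-(furanonylmethyl)-3,8-dioxabicyclo[4.3.0]nonane-2,9-dione (six-membered tether lactone fused to the butyrolactone; C1 open; name as in step 12) | C=C(OS(=O)(=O)C(F)(F)F)C1=CC(=O)[C@](C)(C[C@@H]2OC(=O)C3C(=O)OC[C@H](O)[C@@H]23)O1 | intermediate
18 | C6 methacrylate of 17 (name as in step 13) | C=C(OS(=O)(=O)C(F)(F)F)C1=CC(=O)[C@](C)(C[C@@H]2OC(=O)C3C(=O)OC[C@H](OC(=O)C(C)=C)[C@@H]23)O1 | intermediate
19 | 1-[(dimethylamino)methyl] derivative of 18 | C=C(OS(=O)(=O)C(F)(F)F)C1=CC(=O)[C@](C)(C[C@@H]2OC(=O)C3(CN(C)C)C(=O)OC[C@H](OC(=O)C(C)=C)[C@@H]23)O1 | intermediate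
20 | trimethylammonium iodide of 19 | C=C(OS(=O)(=O)C(F)(F)F)C1=CC(=O)[C@](C)(C[C@@H]2OC(=O)C3(C[N+](C)(C)C)C(=O)OC[C@H](OC(=O)C(C)=C)[C@@H]23)O1.[I-] | intermediate (not isolated)
21 | α-methylene butyrolactone with C6 methacrylate and free primary C5 hydroxyl (name as in step 15) | C=C(OS(=O)(=O)C(F)(F)F)C1=CC(=O)[C@](C)(C[C@@H]2OC(=O)C(=C)[C@H]2[C@H](CO)OC(=O)C(C)=C)O1 | intermediate
22 | C5 aldehyde of 21 (name as in step 16) | C=C(OS(=O)(=O)C(F)(F)F)C1=CC(=O)[C@](C)(C[C@@H]2OC(=O)C(=C)[C@H]2[C@H](C=O)OC(=O)C(C)=C)O1 | intermediate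
23 | CNP0142847.1 (5S,6R,7R,8S,10S in the locants above) | C=C(C)C(=O)O[C@@H]1[C@@H]2C(=C)C(=O)O[C@H]2C[C@]2(C)OC(=CC2=O)C(=C)[C@@H]1O | target

**Step count and risks**

Total steps: 17. Longest linear sequence: 16 steps (from 1 through steps 1 and 3 to 17; the branch from 4 is equally long).

Most likely to fail, in this order:

Step 12. The six-membered closure through the ester tether may be slow (unfavourable ester rotamer), so the malonyl radical could dimerize or be reduced. The alkylcopper intermediate could also lose a β-hydrogen instead of forming the C–O bond, or the C8 radical could add to the furanone. The fallback sets out from 15. The primary hydroxyl would be esterified with mono-tert-butyl malonate (DCC, DMAP) to the mixed malonate F1, which would be iodinated (I2, K2CO3) to the iodomalonate F2. An iodine-atom-transfer radical cyclization ((Bu3Sn)2 cat., light, benzene) should then give the iodo lactone ester F3, with C7 under the same chair control. Treatment with AgOSO2CF3 should ionize C8 and close the butyrolactone through the tert-butyl ester carbonyl with loss of isobutene, which comes back to the route at 17.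

Step 15. Hydroxide may attack the butyrolactone carbonyl of the ammonium salt, the methacryloyl group may migrate to the freed primary hydroxyl, or that hydroxyl may add to the new methylene lactone. The fallback sets out from 17, before the methacrylate is on. The six-membered lactone would be saponified with LiOH (1.1 equiv, THF/H2O, 0 °C) to the hydroxy acid F4. Decarboxylative Mannich methylenation (aqueous CH2O, Et2NH; then NaOAc/AcOH, 70 °C) should give the diol F5. The primary hydroxyl would be silylated (TBSCl, imidazole) to F6, the secondary one acylated with methacrylic anhydride/DMAP to F7, and the silyl group removed with HF·pyridine, which comes back to the route at 21 under acidic conditions where acyl migration is slow.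

Step 17. The ring geometry may override the Felkin preference and give poor facial selectivity at the aldehyde, and oligomerization may compete with ring closure. The fallback sets out from 22. The ring-closed carbinol mixture containing the C5 epimer F8 would be oxidized with DMP to the cross-conjugated enone F9. Reduction with Zn(BH4)2 (Et2O, −78 °C), under chelation between the C5 ketone and the C6 ester oxygen, should deliver hydride to give the 5,6-anti carbinol, which comes back to the route at 23.

Further compounds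
F1 | step 12 | tert-butyl malonate of the primary hydroxyl of 15 | C=C(OS(=O)(=O)C(F)(F)F)C1=CC(=O)[C@](C)(C/C=C\[C@@H](O)COC(=O)CC(=O)OC(C)(C)C)O1
F2 | step 12 | iodomalonate of F1 | C=C(OS(=O)(=O)C(F)(F)F)C1=CC(=O)[C@](C)(C/C=C\[C@@H](O)COC(=O)C(I)C(=O)OC(C)(C)C)O1
F3 | step 12 | atom-transfer product: six-membered lactone with tert-butyl ester on C11 and iodide on C8 (C8 and C11 open) | C=C(OS(=O)(=O)C(F)(F)F)C1=CC(=O)[C@](C)(CC(I)[C@@H]2[C@@H](O)COC(=O)C2C(=O)OC(C)(C)C)O1
F4 | step 15 | α-carboxy butyrolactone with free C5 and C6 hydroxyls | C=C(OS(=O)(=O)C(F)(F)F)C1=CC(=O)[C@](C)(C[C@@H]2OC(=O)C(C(=O)O)[C@H]2[C@@H](O)CO)O1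
F5 | step 15 | α-methylene butyrolactone diol | C=C(OS(=O)(=O)C(F)(F)F)C1=CC(=O)[C@](C)(C[C@@H]2OC(=O)C(=C)[C@H]2[C@@H](O)CO)O1
F6 | step 15 | primary tert-butyldimethylsilyl ether of F5 | C=C(OS(=O)(=O)C(F)(F)F)C1=CC(=O)[C@](C)(C[C@@H]2OC(=O)C(=C)[C@H]2[C@@H](O)CO[Si](C)(C)C(C)(C)C)O1
F7 | step 15 | C6 methacrylate of F6 | C=C(OS(=O)(=O)C(F)(F)F)C1=CC(=O)[C@](C)(C[C@@H]2OC(=O)C(=C)[C@H]2[C@H](CO[Si](C)(C)C(C)(C)C)OC(=O)C(C)=C)O1
F8 | step 17 | C5 epimer of 23 | C=C(C)C(=O)O[C@@H]1[C@@H]2C(=C)C(=O)O[C@H]2C[C@]2(C)OC(=CC2=O)C(=C)[C@H]1O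
F9 | step 17 | C5 ketone (enone) of 23 | C=C(C)C(=O)O[C@@H]1[C@@H]2C(=C)C(=O)O[C@H]2C[C@]2(C)OC(=CC2=O)C(=C)C1=O
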